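**Retrosynthesis**
- Plakortide N is hydrolysed from its methyl ester. The C6–C7 bond is made last, by ipso-vinylation of a cyclic peroxycarbenium ion with an E-vinylsilane. Axial attack on the ring sets C6.
- The only ring, the 1,2-dioxane, forms when a C3 hydroperoxide closes onto the C6 ethyl ketone. The hydroperoxide comes from SN2 of H2O2 on a C3 mesylate, which inverts C3.
- The keto-ester carrying C3 and C4 comes from anti-selective ethyl-cuprate addition to a γ-silyloxy enone made from dimethyl (R)-malate.
- The vinylsilane comes from syn-carbocupration of a terminal alkyne. The alkyne is made from the Johnson–Claisen [3,3] ester, which sets C10 and the E-C11=C12 alkene. The Claisen precursor is the (S,Z)-hept-4-en-3-ol made from L-2-aminobutyric acid.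

Assumption: the configuration is exactly that of the SMILES (3S,4S,6R,10R). Dimethyl (R)-malate and L-2-aminobutyric acid are the cheap chiral inputs. All other reagents are achiral.

---

**Step 1**
Reactants: 1 dimethyl (R)-malate
Product: 2 dimethyl (R)-2-[(tert-butyldimethylsilyl)oxy]butanedioate
Conditions: TBSCl, imidazole, DMF, rt
Reagents that add atoms: TBSCl, CC(C)(C)[Si](C)(C)Cl
Why: Silylation of the secondary alcohol keeps the stereocentre; the bulky silyl ether later directs the Felkin–Anh facial selectivity in Step 4.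

**Step 2**
Reactants: 2
Product: 3 methyl (R)-3-[(tert-butyldimethylsilyl)oxy]-4-oxobutanoate
Conditions: DIBAL-H (1.05 equiv), CH2Cl2, −78 °C; crude used at once
Reagents that add atoms: none
Why: DIBAL-H attacks the more electrophilic α-silyloxy ester and stops at the aluminium hemiacetalate, so only that ester becomes the aldehyde.

**Step 3**
Reactants: 3
Product: 4 methyl (3R,4E)-3-[(tert-butyldimethylsilyl)oxy]-6-oxooct-4-enoate
Conditions: dimethyl (2-oxobutyl)phosphonate, LiCl, i-Pr2NEt, MeCN, 0 °C → rt
Reagents that add atoms: dimethyl (2-oxobutyl)phosphonate, CCC(=O)CP(=O)(OC)OC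
Why: Masamune–Roush Horner–Wadsworth–Emmons olefination gives the E-enone; the mild base avoids epimerising the α-silyloxy aldehyde.

**Step 4**
Reactants: 4
Product: 5 methyl (3R,4S)-3-[(tert-butyldimethylsilyl)oxy]-4-ethyl-6-oxooctanoate
Conditions: Et2CuLi (EtLi, CuI), Et2O, −78 → −40 °C
Reagents that add atoms: lithium diethylcuprate, CC[Cu-]CC.[Li+]
Why: In the conjugate addition the cuprate attacks anti to the γ C–O bond (Felkin–Anh), so the OSi and new Et end up anti and C4 is set as S relative to C3; the later inversion at C3 turns this into the ring-cis 3,4 arrangement.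

**Step 5**
Reactants: 6 L-2-aminobutyric acid
Product: 7 (S)-2-hydroxybutanoic acid
Conditions: NaNO2, 1 M aq. H2SO4, 0 °C → rt
Reagents that add atoms: water, O
Why: Diazotisation of an α-amino acid proceeds through an α-lactone (double inversion), so the stereocentre is retained and the (S)-hydroxy acid forms.

**Step 6**
Reactants: 7
Product: 8 methyl (S)-2-hydroxybutanoate
Conditions: MeOH, cat. H2SO4, reflux
Reagents that add atoms: methanol, CO
Why: Fischer esterification leaves the α-stereocentre untouched.

**Step 7**
Reactants: 8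
Product: 9 methyl (S)-2-[(tert-butyldimethylsilyl)oxy]butanoate
Conditions: TBSCl, imidazole, DMF, rt
Reagents that add atoms: TBSCl, CC(C)(C)[Si](C)(C)Cl
Why: The silyl ether protects the alcohol so that the aldehyde from Step 8 survives the basic ylide in Step 9.

**Step 8**
Reactants: 9
Product: 10 (S)-2-[(tert-butyldimethylsilyl)oxy]butanal
Conditions: DIBAL-H (1.05 equiv), CH2Cl2, −78 °C; crude used at once
Reagents that add atoms: none
Why: Partial reduction of the ester at low temperature stops at the aldehyde, and the α-silyloxy stereocentre is retained.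

**Step 9**
Reactants: 10
Product: 11 tert-butyldimethyl{[(3S,4Z)-hept-4-en-3-yl]oxy}silane
Conditions: PrPPh3Br, KHMDS, THF, −78 °C → rt
Reagents that add atoms: propyltriphenylphosphonium bromide, CCC[P+](c1ccccc1)(c1ccccc1)c1ccccc1.[Br-]
Why: A salt-free non-stabilised ylide gives the Z-alkene under kinetic Wittig control, with the stereocentre unchanged.

**Step 10**
Reactants: 11
Product: 12 (3S,4Z)-hept-4-en-3-ol
Conditions: TBAF, THF, 0 °C
Reagents that add atoms: none
Why: Fluoride cleaves the silyl ether and releases the allylic alcohol needed for the Claisen rearrangement.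

**Step 11 (key [3,3] sigmatropic step)**
Reactants: 12
Product: 13 ethyl (3R,4E)-3-ethylhept-4-enoate
Conditions: CH3C(OEt)3 (5 equiv), EtCO2H (cat.), 140 °C, EtOH removed
Reagents that add atoms: triethyl orthoacetate, CC(OCC)(OCC)OCC
Why: Johnson–Claisen rearrangement goes through a chair transition state with the carbinol ethyl pseudo-equatorial, so the new C–C bond forms suprafacially. This transfers the carbinol chirality to C10 (the Z-alkene reverses the sense, so the (S)-alcohol gives the (R)-centre) and fixes the new C11=C12 bond as E.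

**Step 12**
Reactants: 13
Product: 14 (3R,4E)-3-ethylhept-4-enal
Conditions: DIBAL-H (1.05 equiv), CH2Cl2, −78 °C
Reagents that add atoms: none
Why: Controlled partial reduction gives the aldehyde; the β-stereocentre cannot epimerise.

**Step 13**
Reactants: 14
Product: 15 (4R,5E)-4-ethyloct-5-en-1-yne
Conditions: Ohira–Bestmann reagent, K2CO3, MeOH, rt
Reagents that add atoms: dimethyl (1-diazo-2-oxopropyl)phosphonate, COP(=O)(OC)C(=[N+]=[N-])C(C)=O
Why: The Seyferth–Gilbert–type homologation adds one carbon (C7) under mild base and leaves the β-stereocentre and the E-alkene intact.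

**Step 14**
Reactants: 15
Product: 16 trimethyl[(1E,4R,5E)-2,4-diethylocta-1,5-dien-1-yl]silane
Conditions: Et2CuMgBr (EtMgBr 2.5 equiv, CuBr·SMe2 1.1 equiv), Et2O, −40 → −15 °C; then TMSCl, −15 °C → rt
Reagents that add atoms: ethylmagnesium bromide, CC[Mg]Br; chlorotrimethylsilane, C[Si](C)(C)Cl
Why: Normant syn-carbocupration puts Et on the internal alkyne carbon and the metal on the terminal carbon cis to it; TMSCl then traps this to give the E-vinylsilane (Si trans to C9).

**Step 15**
Reactants: 5
Product: 17 methyl (3R,4S)-4-ethyl-3-hydroxy-6-oxooctanoate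
Conditions: HF·pyridine, pyridine/THF, 0 °C → rt
Reagents that add atoms: none
Why: Buffered fluoride removes the secondary silyl ether while keeping the β-hydroxy ester from eliminating or undergoing retro-aldol.

**Step 16**
Reactants: 17
Product: 18 methyl (3R,4S)-4-ethyl-3-(methylsulfonyloxy)-6-oxooctanoate
Conditions: MsCl, Et3N, CH2Cl2, −40 °C
Reagents that add atoms: methanesulfonyl chloride, CS(=O)(=O)Cl
Why: The secondary alcohol is converted into a leaving group without touching the stereocentre.

**Step 17 (1,2-dioxane ring formation)**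
Reactants: 18
Product: 19 methyl 2-[(3S,4S)-4,6-diethyl-6-hydroxy-1,2-dioxan-3-yl]acetate (C6 anomeric mixture)
Conditions: 30% aq. H2O2 (10 equiv), K2CO3, THF/H2O, 0 °C → rt
Reagents that add atoms: hydrogen peroxide, OO
Why: HOO⁻ displaces the mesylate by SN2 with inversion, which sets C3 as S and makes the C3/C4 relationship ring-cis; the hydroperoxide then adds to the C6 ketone to give the cyclic peroxyhemiketal.

**Step 18**
Reactants: 19, 16
Product: 20 methyl 2-[(3S,4S,6R)-4,6-diethyl-6-[(1E,4R,5E)-2,4-diethylocta-1,5-dien-1-yl]-1,2-dioxan-3-yl]acetate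
Conditions: TMSOTf (1.5 equiv), CH2Cl2, −78 °C
Reagents that add atoms: none
Why: TMSOTf ionises the hemiketal to a peroxycarbenium ion; the vinylsilane attacks at its silicon-bearing carbon (β-silyl cation, then loss of TMS) with retention of alkene geometry. Attack is axial on the conformer with C4-Et equatorial, so the alkenyl group ends up trans to the C3 side chain and C6 is set as R.

**Step 19**
Reactants: 20
Product: 21 plakortide N, 2-[(3S,4S,6R)-4,6-diethyl-6-[(1E,4R,5E)-2,4-diethylocta-1,5-dien-1-yl]-1,2-dioxan-3-yl]acetic acid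
Conditions: LiOH, THF/H2O, 0 °C → rt; pH 4 work-up
Reagents that add atoms: none
Why: Mild saponification releases the acid without touching the peroxide, the alkenes or any stereocentre.

---

**Compound list**

| No. | Name | SMILES | Role |
|---|---|---|---|
| 1 | dimethyl (R)-malate | COC(=O)C[C@@H](O)C(=O)OC | starting material |
| 2 | dimethyl (R)-2-(TBSO)butanedioate | COC(=O)C[C@@H](O[Si](C)(C)C(C)(C)C)C(=O)OC | intermediate |
| 3 | methyl (R)-3-(TBSO)-4-oxobutanoate | COC(=O)C[C@@H](O[Si](C)(C)C(C)(C)C)C=O | intermediate |
| 4 | methyl (3R,4E)-3-(TBSO)-6-oxooct-4-enoate | COC(=O)C[C@@H](O[Si](C)(C)C(C)(C)C)/C=C/C(=O)CC | intermediate |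
| 5 | methyl (3R,4S)-3-(TBSO)-4-ethyl-6-oxooctanoate | COC(=O)C[C@@H](O[Si](C)(C)C(C)(C)C)[C@@H](CC)CC(=O)CC | intermediate |
| 6 | L-2-aminobutyric acid | CC[C@H](N)C(=O)O | starting material |
| 7 | (S)-2-hydroxybutanoic acid | CC[C@H](O)C(=O)O | intermediate |
| 8 | methyl (S)-2-hydroxybutanoate | CC[C@H](O)C(=O)OC | intermediate |
| 9 | methyl (S)-2-(TBSO)butanoate | CC[C@H](O[Si](C)(C)C(C)(C)C)C(=O)OC | intermediate |
| 10 | (S)-2-(TBSO)butanal | CC[C@H](O[Si](C)(C)C(C)(C)C)C=O | intermediate |
| 11 | (3S,4Z)-3-(TBSO)hept-4-ene | CC[C@H](O[Si](C)(C)C(C)(C)C)/C=C\CC | intermediate |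
| 12 | (3S,4Z)-hept-4-en-3-ol | CC[C@H](O)/C=C\CC | intermediate |
| 13 | ethyl (3R,4E)-3-ethylhept-4-enoate | CCOC(=O)C[C@@H](CC)/C=C/CC | intermediate |
| 14 | (3R,4E)-3-ethylhept-4-enal | O=CC[C@@H](CC)/C=C/CC | intermediate |
| 15 | (4R,5E)-4-ethyloct-5-en-1-yne | C#CC[C@@H](CC)/C=C/CC | intermediate |
| 16 | trimethyl[(1E,4R,5E)-2,4-diethylocta-1,5-dien-1-yl]silane | C[Si](C)(C)/C=C(\CC)C[C@@H](CC)/C=C/CC | intermediate |
| 17 | methyl (3R,4S)-4-ethyl-3-hydroxy-6-oxooctanoate | COC(=O)C[C@@H](O)[C@@H](CC)CC(=O)CC | intermediate |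
| 18 | methyl (3R,4S)-4-ethyl-3-(mesyloxy)-6-oxooctanoate | COC(=O)C[C@@H](OS(C)(=O)=O)[C@@H](CC)CC(=O)CC | intermediate |
| 19 | methyl 2-[(3S,4S)-4,6-diethyl-6-hydroxy-1,2-dioxan-3-yl]acetate | CCC1(O)C[C@H](CC)[C@H](CC(=O)OC)OO1 | intermediate |
| 20 | methyl ester of plakortide N | CC/C=C/[C@H](CC)C/C(=C/[C@@]1(CC)C[C@H](CC)[C@H](CC(=O)OC)OO1)CC | intermediate |
| 21 | plakortide N | CC/C=C/[C@H](CC)C/C(=C/[C@@]1(CC)C[C@H](CC)[C@H](CC(=O)O)OO1)CC | target |

---

**Total steps:** 19.
**Longest linear sequence:** 12 steps (L-2-aminobutyric acid → Steps 5–14 → Steps 18 and 19).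

**Three steps most likely to fail**
1. **Step 17 (HOO⁻ on the β-branched β-mesyloxy ester).** Elimination to the enoate, γ-keto cyclopropanation or carbonyl-oxygen participation could compete with the SN2.
   - Fallback: carry C1 as CH2OTBDPS (from the malate-derived triol) so there is no acidifying carbonyl during the displacement, and oxidise C1 to the acid at the very end.
2. **Step 18 (ipso-vinylation of a hindered tertiary peroxycarbenium).** Reactivity or axial selectivity may fall short.
   - Fallback: add the alkenylmagnesium from Step 14 (no TMSCl quench) to ketone 18, convert the tertiary allylic alcohol to the tertiary hydroperoxide with H2O2 and cat. acid, and close the ring by intramolecular SN2 with K2CO3; separate the C6 epimers by HPLC.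
3. **Step 2 (regioselective DIBAL-H reduction of the malate diester).** Reduction of the wrong ester, or over-reduction, would give the wrong aldehyde.
   - Fallback: reduce free dimethyl (R)-malate with BH3·SMe2/cat. NaBH4 (hydroxyl-directed) to the 3,4-diol, bis-silylate, selectively remove the primary TBS (PPTS, MeOH), and oxidise at once with Dess–Martin periodinane to give 3.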